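(The readings stem from a simulated flask on assumed constants, and the scatter is random.)

The invariant I would trust on Monday's run, the flask at 20 °C we are asked about, is not points per minute but points per doubling of the clock. From 10.0 min to 20.0 min the target climbs from 50% to 58%, so the doubling gain is 8 percentage points: the points of target won each time the elapsed time doubles. It is a reading, and each reading behind it scatters by 1.5 points.

| flask | starting material | partner A | partner B | temperature | remark | time |
|---|---|---|---|---|---|---|
| Monday's | 1 M | 1 equiv | 3 equiv | 20 °C | the very flask that is asked about, followed so far |  |
| Saturday's | 1 M | 1 equiv | 3 equiv | 26 °C | run made earlier |  |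
| flask | 1.0 M | 1.00 equiv | 3.00 equiv | 20 °C |  | 25 min |

| Monday's: time / min | Monday's: target / % | Saturday's: time / min | Saturday's: target / % |
|---|---|---|---|
| 5.00 | 39 | 5.00 | 48 |
| 10.0 | 50 | 10.0 | 55 |
| 15.0 | 57 | 15.0 | 60 |
| 20.0 | 58 | 20.0 | 66 |
| 25.0 | 64 | 25.0 | 69 |

(scatter of a reading: 1.5 percentage points)

- what is taken out of target is counted as made

- larch: at 25 min raise the temperature by 10 K, then wait 12 min
- cedar: change nothing and wait 12 min more
- oak: at 25 min take out 90% of the target then present, then wait 12 min

- target, in percent of the starting material first charged, at 25 min
- what to do for the largest gain in target; "none" if nothing gains more than 2 percentage points (larch / cedar / oak / none)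
- target present, with what was taken out counted in, in percent of the starting material first charged, after cedar
- target present, with what was taken out counted in, in percent of the starting material first charged, after oak

You have a next step to choose, so price each option. Cedar takes the clock from 25 min to 37.0 min, which at the doubling gain is worth 4.5 points, and from the last reading of 64% that means 68.5%. Saturday's run, at 26 °C, lies on average 6 points above Monday's at equal times. I read that as a faster clock, and larch's rise of 10 K is larger than the warming between those two runs, so I rank larch ahead of cedar without putting a price on it. Neither run had target removed, so oak has no reading behind it, and my choice is larch.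

The forecast differs. It puts the flask at 63.5%, cedar at 68% and oak at 75%, and it chooses oak, while granting that “it depends on the slowing being product-driven”.

The flask stands at 61.5%, and the best move is larch: larch gains 7.3 points, while cedar and oak gain 4.1 points and 4.1 points, both ending at 65.6%. The doubling gain had priced cedar at 4.5 points.

    starting material + partner B → open intermediate (k = 0.0100 M⁻¹ s⁻¹, Ea = 58.0 kJ mol⁻¹)
    partner B + partner A → second intermediate (k = 0.0120 M⁻¹ s⁻¹, Ea = 44.0 kJ mol⁻¹)
    open intermediate + second intermediate → target (k = 0.0100 M⁻¹ s⁻¹, Ea = 58.0 kJ mol⁻¹)
    2 second intermediate → homo product (k = 0.00580 M⁻¹ s⁻¹, Ea = 74.0 kJ mol⁻¹)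
    partner A ⇌ dormant form (K = 6.90, k = 0.00980 s⁻¹, Ea = 70.0 kJ mol⁻¹, ΔH = −15.0 kJ mol⁻¹)
    (constants at 20 °C)

In the asked flask, partner B's half-life by its step with partner A lengthens from 2.9 min at 0.485 min to 190 min at 25.0 min, when free partner A, the limiting reagent, stands at 0.517% of its charge beside 0.0804 M of dormant form. On the neighbour flask read at 15 min, going back from 61.5% by the doubling gain gives 55.6%; the computed value is 55.8%.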